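The cyclopentenone atoms are labelled as follows: C1 is the ketone carbon, C2=C3 the alkene, C4 and C5 the carbinol carbons, C6 the acetoxy carbon of the chain. Everything rests on cutting the ring bond C2–C3. The key step exploits that both C2 and C3 are bare CH positions of the five-membered ring, so a diazoketone carbon (C2) can be joined to a silyloxymethyl carbon (C3) by rhodium-carbenoid 1,5 C–H insertion, which makes that bond and the carbocycle in one operation; silanol loss then gives the enone. The precursor is an acyclic diazoketone already holding all three stereocentres and the C6 acetate, with O4 and O5 tied in a di-tert-butylsilylene ring.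

Key step: step 9

Remarks on the design
- The carboxyl group is carried as a benzyl ester, so that it can be freed by hydrogenolysis without touching the C6 acetate.
- The acetate is placed on O6 before the diol is made, so that the O4/O5 pair is the only diol present when the silylene is installed.
- Assumption: in step 3 the lipase treats the branched alkenyl-ester arm as the large substituent (usual empirical preference for secondary alcohols), so the (R)-alcohol is acetylated and the (S)-alcohol is recovered; with the opposite preference the (S)-acetate 9 would form directly.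

Step 1
Reactants: 1 tert-butyldimethyl(prop-2-yn-1-yloxy)silane; 2 benzyl chloroformate
Product: 4 benzyl 4-[(tert-butyldimethylsilyl)oxy]but-2-ynoate, via lithium acetylide 3 (not isolated)
Conditions: n-BuLi, THF, −78 °C; then 2, −78 → 0 °C
Reagents that add atoms: n-butyllithium, [Li]CCCC (lithium of intermediate 3 only)
Why: Acetylide acylation, in which the lithium acetylide adds to the chloroformate carbonyl and chloride leaves (addition–elimination), is the standard entry to ynoates and creates no stereocentre.

Step 2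
Reactants: 4 benzyl 4-[(tert-butyldimethylsilyl)oxy]but-2-ynoate; 5 pentadecanal
Product: 7 racemic benzyl (2Z)-4-[(tert-butyldimethylsilyl)oxy]-2-(1-hydroxypentadecyl)but-2-enoate, via vinylalane 6 (not isolated)
Conditions: i-Bu2AlH, NMO (N-methylmorpholine N-oxide), THF, 0 °C; then 5, 0 °C → rt; aqueous work-up
Reagents that add atoms: diisobutylaluminium hydride, CC(C)C[AlH]CC(C)C (aluminium fragment of intermediate 6 only)
Why: Conjugate hydroalumination of the ynoate followed by aldol addition of the α-aluminated enoate (the vinylalane route to Morita–Baylis–Hillman-type adducts) adds H and Al syn and replaces the C–Al bond with retention, so CH2OTBS should end up cis to the ester (Z), while the carbinol centre forms as a racemate.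

Step 3
Reactants: 7 racemic benzyl (2Z)-4-[(tert-butyldimethylsilyl)oxy]-2-(1-hydroxypentadecyl)but-2-enoate
Product: 8 benzyl (2Z)-4-[(tert-butyldimethylsilyl)oxy]-2-[(1S)-1-hydroxypentadecyl]but-2-enoate
Conditions: immobilised Burkholderia cepacia lipase, vinyl acetate, MTBE, 35 °C, run to slightly beyond half conversion; chromatography
Reagents that add atoms: none
Why: Lipase-catalysed kinetic resolution by irreversible transesterification should acetylate the (R)-alcohol and leave the (S)-alcohol, which is separated from the acetate, so the C6 configuration is fixed here.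

Step 4
Reactants: 8 benzyl (2Z)-4-[(tert-butyldimethylsilyl)oxy]-2-[(1S)-1-hydroxypentadecyl]but-2-enoate
Product: 9 benzyl (2Z)-2-[(1S)-1-(acetyloxy)pentadecyl]-4-[(tert-butyldimethylsilyl)oxy]but-2-enoate
Conditions: Ac2O, pyridine, CH2Cl2, 0 °C → rt
Reagents that add atoms: acetic anhydride, CC(=O)OC(C)=O
Why: O-Acylation of the secondary alcohol leaves the C6–O bond intact (retention), and DMAP is left out to avoid SN2′ transposition of the activated allylic acetate.

Step 5
Reactants: 9 benzyl (2Z)-2-[(1S)-1-(acetyloxy)pentadecyl]-4-[(tert-butyldimethylsilyl)oxy]but-2-enoate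
Product: 10 benzyl (2R,3S)-2-[(1S)-1-(acetyloxy)pentadecyl]-4-[(tert-butyldimethylsilyl)oxy]-2,3-dihydroxybutanoate
Conditions: OsO4 (cat.), NMO, citric acid, t-BuOH/H2O (1:1), rt; used directly in step 6
Reagents that add atoms: osmium tetroxide, O=[Os](=O)(=O)=O; N-methylmorpholine N-oxide, C[N+]1([O-])CCOCC1; water, O
Why: Catalytic syn-dihydroxylation (osmylation with NMO as reoxidant, acidic variant for electron-poor alkenes) adds both oxygens to one face of the Z-alkene, which fixes C4 relative to C5, and attack anti to the C6–O bond in the conformer with C6–H eclipsing the alkene (the empirical rule for allylic oxygen-substituted alkenes, reinforced by the geminal ester) should set C4 and C5 relative to C6 as in the target, while the acidic medium suppresses acetyl migration.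

Step 6
Reactants: 10 benzyl (2R,3S)-2-[(1S)-1-(acetyloxy)pentadecyl]-4-[(tert-butyldimethylsilyl)oxy]-2,3-dihydroxybutanoate
Product: 11 benzyl (4S,5S)-4-[(1S)-1-(acetyloxy)pentadecyl]-2,2-di-tert-butyl-5-{[(tert-butyldimethylsilyl)oxy]methyl}-1,3,2-dioxasilolane-4-carboxylate
Conditions: t-Bu2Si(OTf)2, 2,6-lutidine, CH2Cl2, 0 °C → rt
Reagents that add atoms: di-tert-butylsilyl bis(trifluoromethanesulfonate), CC(C)(C)[Si](OS(=O)(=O)C(F)(F)F)(OS(=O)(=O)C(F)(F)F)C(C)(C)C
Why: Cyclic silylene formation with the bis-triflate, which is reactive enough to silylate the tertiary hydroxyl once the secondary one has reacted, can only bridge O4 and O5 because these are the only free hydroxyls; no stereocentre is touched.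

Step 7
Reactants: 11 benzyl (4S,5S)-4-[(1S)-1-(acetyloxy)pentadecyl]-2,2-di-tert-butyl-5-{[(tert-butyldimethylsilyl)oxy]methyl}-1,3,2-dioxasilolane-4-carboxylate
Product: 12 (4S,5S)-4-[(1S)-1-(acetyloxy)pentadecyl]-2,2-di-tert-butyl-5-{[(tert-butyldimethylsilyl)oxy]methyl}-1,3,2-dioxasilolane-4-carboxylic acid
Conditions: H2 (1 atm), Pd/C, EtOAc, rt
Reagents that add atoms: none
Why: Hydrogenolysis of the benzyl ester is neutral and leaves the acetate, the silyl ether and the silylene untouched in ethyl acetate.

Step 8
Reactants: 12 (4S,5S)-4-[(1S)-1-(acetyloxy)pentadecyl]-2,2-di-tert-butyl-5-{[(tert-butyldimethylsilyl)oxy]methyl}-1,3,2-dioxasilolane-4-carboxylic acid; 13 trimethylsilyldiazomethane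
Product: 15 (1S)-1-[(4S,5S)-2,2-di-tert-butyl-5-{[(tert-butyldimethylsilyl)oxy]methyl}-4-(diazoacetyl)-1,3,2-dioxasilolan-4-yl]pentadecyl acetate, via acid chloride 14 (not isolated)
Conditions: 1-chloro-N,N,2-trimethylprop-1-en-1-amine, CH2Cl2, 0 °C → rt; then 13 (excess), THF/MeCN, 0 °C → rt
Reagents that add atoms: 1-chloro-N,N,2-trimethylprop-1-en-1-amine, CC(C)=C(Cl)N(C)C (chlorine of intermediate 14 only)
Why: Neutral acid chloride formation with the α-chloroenamine followed by C-acylation of the diazoalkane (Arndt–Eistert-type diazoketone synthesis, the silyl group leaving as TMSCl) should work without acid-induced desilylation, and because the acid chloride has no α-hydrogen neither ketene formation nor epimerisation at C5 is possible.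

Step 9
Reactants: 15 (1S)-1-[(4S,5S)-2,2-di-tert-butyl-5-{[(tert-butyldimethylsilyl)oxy]methyl}-4-(diazoacetyl)-1,3,2-dioxasilolan-4-yl]pentadecyl acetate
Product: 16 (1S)-1-[(3aS,6aS)-2,2-di-tert-butyl-6-[(tert-butyldimethylsilyl)oxy]-4-oxotetrahydro-3aH-cyclopenta[d][1,3,2]dioxasilol-3a-yl]pentadecyl acetate (both epimers at the silyloxy carbon C3)
Conditions: Rh2(OAc)4 (2 mol %), CH2Cl2, rt, slow addition of 15
Reagents that add atoms: none
Why: Rh2(OAc)4 decomposes the diazoketone with loss of N2 to an electrophilic rhodium carbenoid at C2, which inserts into a C3–H bond through a concerted, asynchronous three-centre transition state with hydride-transfer character, forming the C2–C3 bond and releasing the catalyst. The closest known reaction type is the Rh2(OAc)4-catalysed intramolecular 1,5 C–H insertion of α-diazoketones into C–H bonds next to an ether or silyl ether oxygen, which gives 3-oxygenated cyclopentanones. The carbocycle C1–C2–C3–C4–C5 closes in the 1,5-insertion mode, and because the dioxasilolane holds the CH2OTBS arm and the diazoacetyl arm cis on neighbouring ring carbons, only the cis-fused bicyclo[3.3.0] system can form and C4 and C5 keep their configuration. The new stereocentre at C3 needs no control (the silyloxy group is expected mainly on the convex face), since C3 becomes sp2 in step 10. The step needs site selectivity against 1,5-insertion into the chain C7–H bonds and against ylide formation at O4: the C3–H bonds are activated by the adjacent silyloxy oxygen and pre-oriented by the ring, the C7–H bonds are deactivated inductively by the C6 acetate, the bulky and weakly basic silyl-bound oxygens resist oxonium ylide formation, and insertion at C4–H or C6–H would give four-membered rings. Slow addition keeps the diazo concentration low and so suppresses carbene dimerisation.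

Step 10
Reactants: 16 (1S)-1-[(3aS,6aS)-2,2-di-tert-butyl-6-[(tert-butyldimethylsilyl)oxy]-4-oxotetrahydro-3aH-cyclopenta[d][1,3,2]dioxasilol-3a-yl]pentadecyl acetate
Product: 17 (1S)-1-[(3aS,6aS)-2,2-di-tert-butyl-4-oxo-4,6a-dihydro-3aH-cyclopenta[d][1,3,2]dioxasilol-3a-yl]pentadecyl acetate
Conditions: DBU, CH2Cl2, 0 °C → rt
Reagents that add atoms: none
Why: E1cB β-elimination of silanolate from the β-silyloxy ketone can proceed only through the C2 enolate because C5 is quaternary, so both C3 epimers converge on the C2=C3 enone, and the cis ring fusion prevents epimerisation at C4.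

Step 11
Reactants: 17 (1S)-1-[(3aS,6aS)-2,2-di-tert-butyl-4-oxo-4,6a-dihydro-3aH-cyclopenta[d][1,3,2]dioxasilol-3a-yl]pentadecyl acetate
Product: 18 (1S)-1-[(1R,5S)-1,5-dihydroxy-2-oxocyclopent-3-en-1-yl]pentadecyl acetate (target; (4S,5R,6S) in the atom labels used here)
Conditions: HF·pyridine, pyridine, THF, 0 °C
Reagents that add atoms: none
Why: Fluoride-mediated cleavage of the two Si–O bonds of the strained silylene under mildly acidic conditions should free the cis-diol without hydrolysing or shifting the acetate and without retro-aldol cleavage; no stereocentre is touched.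

Compound list
1 | tert-butyldimethyl(prop-2-yn-1-yloxy)silane | C#CCO[Si](C)(C)C(C)(C)C | starting material
2 | benzyl chloroformate | O=C(Cl)OCc1ccccc1 | starting material
3 | lithium acetylide of 1 | [Li]C#CCO[Si](C)(C)C(C)(C)C | intermediate (not isolated)
4 | benzyl 4-[(tert-butyldimethylsilyl)oxy]but-2-ynoate | O=C(OCc1ccccc1)C#CCO[Si](C)(C)C(C)(C)C | intermediate
5 | pentadecanal | CCCCCCCCCCCCCCC=O | starting material
6 | benzyl 2-(diisobutylalumanyl)-4-[(tert-butyldimethylsilyl)oxy]but-2-enoate, Al cis to the vinylic H and CH2OTBS cis to the ester | CC(C)C[Al](CC(C)C)/C(C(=O)OCc1ccccc1)=C/CO[Si](C)(C)C(C)(C)C | intermediate (not isolated)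
7 | racemic benzyl (2Z)-4-[(tert-butyldimethylsilyl)oxy]-2-(1-hydroxypentadecyl)but-2-enoate | CCCCCCCCCCCCCCC(O)/C(C(=O)OCc1ccccc1)=C/CO[Si](C)(C)C(C)(C)C | intermediate
8 | benzyl (2Z)-4-[(tert-butyldimethylsilyl)oxy]-2-[(1S)-1-hydroxypentadecyl]but-2-enoate | CCCCCCCCCCCCCC[C@H](O)/C(C(=O)OCc1ccccc1)=C/CO[Si](C)(C)C(C)(C)C | intermediate
9 | benzyl (2Z)-2-[(1S)-1-(acetyloxy)pentadecyl]-4-[(tert-butyldimethylsilyl)oxy]but-2-enoate | CCCCCCCCCCCCCC[C@H](OC(C)=O)/C(C(=O)OCc1ccccc1)=C/CO[Si](C)(C)C(C)(C)C | intermediate
10 | benzyl (2R,3S)-2-[(1S)-1-(acetyloxy)pentadecyl]-4-[(tert-butyldimethylsilyl)oxy]-2,3-dihydroxybutanoate | CCCCCCCCCCCCCC[C@H](OC(C)=O)[C@@](O)(C(=O)OCc1ccccc1)[C@@H](O)CO[Si](C)(C)C(C)(C)C | intermediate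
11 | benzyl (4S,5S)-4-[(1S)-1-(acetyloxy)pentadecyl]-2,2-di-tert-butyl-5-{[(tert-butyldimethylsilyl)oxy]methyl}-1,3,2-dioxasilolane-4-carboxylate | CCCCCCCCCCCCCC[C@H](OC(C)=O)[C@@]1(O[Si](C(C)(C)C)(C(C)(C)C)O[C@H]1CO[Si](C)(C)C(C)(C)C)C(=O)OCc1ccccc1 | intermediate
12 | (4S,5S)-4-[(1S)-1-(acetyloxy)pentadecyl]-2,2-di-tert-butyl-5-{[(tert-butyldimethylsilyl)oxy]methyl}-1,3,2-dioxasilolane-4-carboxylic acid | CCCCCCCCCCCCCC[C@H](OC(C)=O)[C@@]1(O[Si](C(C)(C)C)(C(C)(C)C)O[C@H]1CO[Si](C)(C)C(C)(C)C)C(=O)O | intermediate
13 | trimethylsilyldiazomethane | C[Si](C)(C)C=[N+]=[N-] | starting material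
14 | acid chloride of 12, (4S,5S)-configured 1,3,2-dioxasilolane-4-carbonyl chloride | CCCCCCCCCCCCCC[C@H](OC(C)=O)[C@@]1(O[Si](C(C)(C)C)(C(C)(C)C)O[C@H]1CO[Si](C)(C)C(C)(C)C)C(=O)Cl | intermediate (not isolated)
15 | (1S)-1-[(4S,5S)-2,2-di-tert-butyl-5-{[(tert-butyldimethylsilyl)oxy]methyl}-4-(diazoacetyl)-1,3,2-dioxasilolan-4-yl]pentadecyl acetate | CCCCCCCCCCCCCC[C@H](OC(C)=O)[C@@]1(O[Si](C(C)(C)C)(C(C)(C)C)O[C@H]1CO[Si](C)(C)C(C)(C)C)C(=O)C=[N+]=[N-] | intermediate (precursor of the key step)
16 | (1S)-1-[(3aS,6aS)-2,2-di-tert-butyl-6-[(tert-butyldimethylsilyl)oxy]-4-oxotetrahydro-3aH-cyclopenta[d][1,3,2]dioxasilol-3a-yl]pentadecyl acetate, silyloxy carbon as both epimers | CCCCCCCCCCCCCC[C@H](OC(C)=O)[C@@]1(O[Si](C(C)(C)C)(C(C)(C)C)O2)C(=O)CC(O[Si](C)(C)C(C)(C)C)[C@@H]12 | intermediate (product of the key step)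
17 | (1S)-1-[(3aS,6aS)-2,2-di-tert-butyl-4-oxo-4,6a-dihydro-3aH-cyclopenta[d][1,3,2]dioxasilol-3a-yl]pentadecyl acetate | CCCCCCCCCCCCCC[C@H](OC(C)=O)[C@@]1(O[Si](C(C)(C)C)(C(C)(C)C)O2)C(=O)C=C[C@@H]12 | intermediate
18 | (1S)-1-[(1R,5S)-1,5-dihydroxy-2-oxocyclopent-3-en-1-yl]pentadecyl acetate | CCCCCCCCCCCCCC[C@H](OC(C)=O)[C@@]1(O)C(=O)C=C[C@@H]1O | target

Total step count: 11. Longest linear sequence: 11 steps (1 → 18); 2, 5 and 13 are commercial and enter directly.

Steps most likely to fail

1. Step 9. What may go wrong: the carbenoid is diverted before it reaches the C3–H bond, by insertion into the chain C7–H bonds, by attack of O4 on the carbenoid (oxonium ylide, then silyl shift), or by carbene dimerisation. Fallback (carbonyl condensation in place of carbenoid chemistry, forming the same C2–C3 bond): setting out from acid 12, the acid chloride 14 is generated as in step 8 and treated with Me2CuLi (THF, −78 °C), which should give the methyl ketone F1 without touching the acetate. CSA in MeOH/CH2Cl2 at 0 °C should then cleave the primary silyl ether while the hindered silylene survives mild acid, giving the hydroxy ketone F2 (possibly resting as its cyclic hemiketal). Dess–Martin periodinane (NaHCO3, CH2Cl2) should give the keto aldehyde F3. An intramolecular aldol condensation (dibenzylammonium trifluoroacetate, benzene, 50 °C) should then close the ring, since the methyl group is the only productive enolisation site (C5 is quaternary) and the silylene ring disfavours β-elimination from the aldehyde side, and dehydration gives enone 17, where the route is rejoined for step 11.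

2. Step 5. What may go wrong: insufficient facial discrimination in the osmylation, because an acyloxy group steers less strongly than an ether, together with acetyl migration onto the new hydroxyls during isolation. Fallback (an ether on O6 during the osmylation, the acetate introduced afterwards): setting out from alcohol 8, 4-methoxybenzyl trichloroacetimidate with Sc(OTf)3 (cat.) in toluene at 0 °C should give the 4-methoxybenzyl ether F4. Osmylation (OsO4 cat., NMO, acetone/H2O) of this allylic ether is expected to follow the anti rule more strictly and give the diol F5. t-Bu2Si(OTf)2/2,6-lutidine should give the silylene F6, and DDQ in CH2Cl2/pH 7 buffer should remove the 4-methoxybenzyl group to give the C6 alcohol F7. Ac2O, DMAP and pyridine then give 11, where the route is rejoined for step 7.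

3. Step 3. What may go wrong: slow or poorly selective enzymatic acylation, because both groups on the carbinol carbon are large. Fallback (asymmetric reduction in place of resolution): setting out from racemic alcohol 7, Dess–Martin periodinane (NaHCO3, CH2Cl2, 0 °C) should give the ketone F8. Corey–Bakshi–Shibata reduction with (R)-2-methyl-CBS-oxazaborolidine and catecholborane (toluene, −78 °C) should then deliver hydride to the face that gives the (S)-alcohol 8, with the α-branched alkenyl arm acting as the large group and the low temperature favouring 1,2- over 1,4-reduction; the route is rejoined at 8 for step 4.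

Further compounds
F1 | step 9 | (1S)-1-[(4S,5S)-4-acetyl-2,2-di-tert-butyl-5-{[(tert-butyldimethylsilyl)oxy]methyl}-1,3,2-dioxasilolan-4-yl]pentadecyl acetate | CCCCCCCCCCCCCC[C@H](OC(C)=O)[C@@]1(O[Si](C(C)(C)C)(C(C)(C)C)O[C@H]1CO[Si](C)(C)C(C)(C)C)C(C)=O
F2 | step 9 | (1S)-1-[(4S,5S)-4-acetyl-2,2-di-tert-butyl-5-(hydroxymethyl)-1,3,2-dioxasilolan-4-yl]pentadecyl acetate | CCCCCCCCCCCCCC[C@H](OC(C)=O)[C@@]1(O[Si](C(C)(C)C)(C(C)(C)C)O[C@H]1CO)C(C)=O
F3 | step 9 | (1S)-1-[(4S,5R)-4-acetyl-2,2-di-tert-butyl-5-formyl-1,3,2-dioxasilolan-4-yl]pentadecyl acetate | CCCCCCCCCCCCCC[C@H](OC(C)=O)[C@@]1(O[Si](C(C)(C)C)(C(C)(C)C)O[C@H]1C=O)C(C)=O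
F4 | step 5 | benzyl (2Z)-4-[(tert-butyldimethylsilyl)oxy]-2-{(1S)-1-[(4-methoxybenzyl)oxy]pentadecyl}but-2-enoate | CCCCCCCCCCCCCC[C@H](OCc1ccc(OC)cc1)/C(C(=O)OCc1ccccc1)=C/CO[Si](C)(C)C(C)(C)C
F5 | step 5 | benzyl (2R,3S)-4-[(tert-butyldimethylsilyl)oxy]-2,3-dihydroxy-2-{(1S)-1-[(4-methoxybenzyl)oxy]pentadecyl}butanoate | CCCCCCCCCCCCCC[C@H](OCc1ccc(OC)cc1)[C@@](O)(C(=O)OCc1ccccc1)[C@@H](O)CO[Si](C)(C)C(C)(C)C
F6 | step 5 | benzyl (4S,5S)-2,2-di-tert-butyl-5-{[(tert-butyldimethylsilyl)oxy]methyl}-4-{(1S)-1-[(4-methoxybenzyl)oxy]pentadecyl}-1,3,2-dioxasilolane-4-carboxylate | CCCCCCCCCCCCCC[C@H](OCc1ccc(OC)cc1)[C@@]1(O[Si](C(C)(C)C)(C(C)(C)C)O[C@H]1CO[Si](C)(C)C(C)(C)C)C(=O)OCc1ccccc1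
F7 | step 5 | benzyl (4S,5S)-2,2-di-tert-butyl-5-{[(tert-butyldimethylsilyl)oxy]methyl}-4-[(1S)-1-hydroxypentadecyl]-1,3,2-dioxasilolane-4-carboxylate | CCCCCCCCCCCCCC[C@H](O)[C@@]1(O[Si](C(C)(C)C)(C(C)(C)C)O[C@H]1CO[Si](C)(C)C(C)(C)C)C(=O)OCc1ccccc1
F8 | step 3 | benzyl (2Z)-4-[(tert-butyldimethylsilyl)oxy]-2-pentadecanoylbut-2-enoate | CCCCCCCCCCCCCCC(=O)/C(C(=O)OCc1ccccc1)=C/CO[Si](C)(C)C(C)(C)C
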